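**Retrosynthetic overview**

1. The target is an ent-labdane. Its trans-decalin has the quaternary C10 (C20 methyl) between C5 and C9, and C9 carries the C11–C15 chain beside the oxygenated C8. Ring B is therefore treated as a 4-oxygenated 2-methylcyclohexanone.
2. Key disconnection (three bonds, ring A): C9–C11 by cuprate addition, C1–C10 by Michael addition of the C10 enolate to an α-silyl vinyl ketone, and C4–C5 by aldol condensation. The components are enone 6, Grignard reagent 12 and silyl enone 17.
3. Ring order: ring B comes from the aromatic ring of phenol 1, with absolute configuration from one CBS reduction (the later C8). Ring A is closed in the key step. C13 comes from hemiester 7.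
4. After the annulation: reductive hydroxymethylation of the Δ4-3-ketone sets C4 and C5, C3 is deoxygenated, C8 goes through ketone, methylene and epoxide to the tertiary alcohol, then angeloylation and oxidation of C15.

Key step: step 13

Remark: labdane numbering is used for the decalin carbons (C18 is the oxygenated carbon on C4, C17 the carbon on C8, C20 the methyl on C10), "syn" and "anti" refer to the C20 methyl, and hemiester 7 and bromovinylsilane 13 are taken as catalogue compounds.

**Route**

Step 1
Reactants: 1 4-methoxy-3-methylphenol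
Product: 2 4,4-dimethoxy-3-methylcyclohexa-2,5-dien-1-one
Conditions: PhI(OAc)2 (1.1 equiv), MeOH, 0 °C to rt
Reagents that add atoms: methanol, CO
Why: Oxidative dearomatisation of a p-alkoxyphenol with PhI(OAc)2 in methanol (quinone monoketal formation) should add methanol at the methoxy-bearing carbon and leave the methyl group on the double bond next to the ketal.

Step 2
Reactants: 2 4,4-dimethoxy-3-methylcyclohexa-2,5-dien-1-one
Product: 3 4,4-dimethoxy-3-methylcyclohex-2-en-1-one
Conditions: H2 (1 atm), RhCl(PPh3)3 (5 mol%), benzene, rt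
Reagents that add atoms: none
Why: Homogeneous hydrogenation with RhCl(PPh3)3 discriminates by alkene substitution, so the disubstituted ring double bond should be reduced while the methyl-bearing trisubstituted enone bond, the ketone and the ketal stay.

Step 3
Reactants: 3 4,4-dimethoxy-3-methylcyclohex-2-en-1-one
Product: 4 (S)-4,4-dimethoxy-3-methylcyclohex-2-en-1-ol
Conditions: (R)-1-methyl-3,3-diphenyltetrahydro-1H,3H-pyrrolo[1,2-c][1,3,2]oxazaborole [(R)-Me-CBS, 0.1 equiv], catecholborane (1.5 equiv), toluene, −78 °C
Reagents that add atoms: none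
Why: Corey–Bakshi–Shibata reduction, in which the alkenyl arm of the enone acts as the large and the CH2 arm as the small substituent, so the (R)-catalyst should deliver hydride to the face that gives the (S)-carbinol (the later C8), the only stereocentre of the decalin series that a reagent introduces.

Step 4
Reactants: 4 (S)-4,4-dimethoxy-3-methylcyclohex-2-en-1-ol
Product: 5 (S)-tert-butyl[(4,4-dimethoxy-3-methylcyclohex-2-en-1-yl)oxy]dimethylsilane
Conditions: TBSCl, imidazole, DMF, rt
Reagents that add atoms: tert-butyldimethylsilyl chloride, CC(C)(C)[Si](C)(C)Cl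
Why: Standard silylation of a secondary allylic alcohol with TBSCl and imidazole, which does not touch the stereocentre.

Step 5
Reactants: 5 (S)-tert-butyl[(4,4-dimethoxy-3-methylcyclohex-2-en-1-yl)oxy]dimethylsilane
Product: 6 (S)-4-(tert-butyldimethylsilyloxy)-2-methylcyclohex-2-en-1-one
Conditions: 5% aq. oxalic acid, SiO2, CH2Cl2, rt
Reagents that add atoms: water, O
Why: Acid-catalysed hydrolysis of an α,β-unsaturated dimethyl ketal goes through a stabilised oxocarbenium ion under conditions that a secondary TBS ether tolerates, and unveils the 2-methyl enone with the silyloxy group at ring position 4.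

Step 6
Reactants: 7 methyl hydrogen (R)-3-methylglutarate [(R)-5-methoxy-3-methyl-5-oxopentanoic acid]
Product: 8 methyl (R)-5-hydroxy-3-methylpentanoate
Conditions: BH3·SMe2 (1.1 equiv), THF, −10 °C to rt; MeOH
Reagents that add atoms: none
Why: Borane reduces a carboxylic acid through its acyloxyborane much faster than an ester (chemoselective borane reduction), so only the free acid arm of 7 should be reduced and the stereocentre, defined by the difference of the two arms, is kept.

Step 7
Reactants: 8 methyl (R)-5-hydroxy-3-methylpentanoate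
Product: 9 methyl (R)-3-methyl-5-(triisopropylsilyloxy)pentanoate
Conditions: TIPSCl, imidazole, DMF, rt
Reagents that add atoms: triisopropylsilyl chloride, CC(C)[Si](Cl)(C(C)C)C(C)C
Why: Silylation of the primary alcohol with TIPSCl and imidazole, carried out at once to forestall lactonisation of the δ-hydroxy ester.

Step 8
Reactants: 9 methyl (R)-3-methyl-5-(triisopropylsilyloxy)pentanoate
Product: 10 (S)-3-methyl-5-(triisopropylsilyloxy)pentan-1-ol
Conditions: LiAlH4, Et2O, 0 °C
Reagents that add atoms: none
Why: Hydride reduction of the methyl ester to the primary alcohol with LiAlH4, which leaves the TIPS ether alone (the descriptor changes from R to S only through the priority rules).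

Step 9
Reactants: 10 (S)-3-methyl-5-(triisopropylsilyloxy)pentan-1-ol
Product: 11 (R)-(5-bromo-3-methylpentyloxy)triisopropylsilane
Conditions: CBr4, PPh3, CH2Cl2, 0 °C
Reagents that add atoms: carbon tetrabromide, BrC(Br)(Br)Br
Why: Appel bromination converts the primary alcohol into the bromide by SN2 displacement of the oxyphosphonium group under neutral conditions that leave the TIPS ether intact.

Step 10
Reactants: 11 (R)-(5-bromo-3-methylpentyloxy)triisopropylsilane
Product: 12 (R)-[3-methyl-5-(triisopropylsilyloxy)pentyl]magnesium bromide (THF solution)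
Conditions: Mg turnings, 1,2-dibromoethane (cat.), THF, 40 °C
Reagents that add atoms: magnesium, [Mg]
Why: Oxidative insertion of magnesium into the primary C–Br bond (Grignard formation) does not affect the remote TIPS ether or the stereocentre, and the titrated solution is used directly.

Step 11
Reactants: 13 (1-bromovinyl)trimethylsilane; 14 propanal
Product: 16 2-(trimethylsilyl)pent-1-en-3-ol (racemic), via [1-(trimethylsilyl)vinyl]magnesium bromide 15 (not isolated)
Conditions: Mg, THF, reflux; then 14, 0 °C; aq. NH4Cl
Reagents that add atoms: none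
Why: Grignard formation from the α-bromovinylsilane and 1,2-addition to the aldehyde gives the racemic allylic alcohol, whose stereocentre is removed in the next step.

Step 12
Reactants: 16 2-(trimethylsilyl)pent-1-en-3-ol
Product: 17 2-(trimethylsilyl)pent-1-en-3-one
Conditions: Dess–Martin periodinane, NaHCO3, CH2Cl2, 0 °C to rt; distilled before use
Reagents that add atoms: none
Why: Dess–Martin oxidation of the secondary allylic alcohol under buffered, non-aqueous conditions should give the polymerisation-prone α-silyl enone, which is used fresh.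

Step 13
Reactants: 6 (S)-4-(tert-butyldimethylsilyloxy)-2-methylcyclohex-2-en-1-one; 12 (R)-[3-methyl-5-(triisopropylsilyloxy)pentyl]magnesium bromide; 17 2-(trimethylsilyl)pent-1-en-3-one
Product: 21 (4aS,5S,6S)-6-(tert-butyldimethylsilyloxy)-1,4a-dimethyl-5-[(3S)-3-methyl-5-(triisopropylsilyloxy)pentyl]-4,4a,5,6,7,8-hexahydronaphthalen-2(3H)-one, via bromomagnesium enolate 18 (not isolated), via α-silyl diketone 19 (not isolated), via desilylated diketone 20 (not isolated)
Conditions: 12 (1.4 equiv), CuBr·SMe2 (0.2 equiv), THF, −78 to −40 °C; then 17 (1.5 equiv), −78 to −20 °C; then NaOMe, MeOH, 0 to 50 °C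
Reagents that add atoms: none
Why: The organocopper species formed from 12 and CuBr·SMe2 transfers the chain to C9 of 6 on the face anti to the C8 silyloxy group and gives the regiodefined bromomagnesium enolate 18; this adds through C10 to the unsubstituted terminus of 17 (C1–C10 bond) on the face anti to the new C9 chain, which creates the quaternary centre with the C20 methyl syn to the chain and leaves the α-silyl diketone 19. Methoxide then cleaves the C–Si bond (to 20), and the C4 enolate of the ethyl ketone attacks the ring carbonyl C5 and loses water, which closes ring A by a 6-(enolexo)-exo-trig aldol condensation. The closest known reaction type is conjugate addition followed by Michael addition to an α-silyl vinyl ketone and aldol condensation (Robinson-type annulation with a Stork–Ganem reagent). C9 is controlled by the C8 stereocentre of 6 and C10 by C9, so the single CBS-derived centre fixes the absolute configuration of the decalin. The step needs 1,4- over 1,2-addition (secured by copper), C-alkylation at the more substituted α-carbon without enolate equilibration (low temperature and the high reactivity of 17, whose silyl group also suppresses polymerisation), and two anti additions (secured by the bulky silyloxy group and by the C9 chain).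

Step 14
Reactants: 21 bicyclic enone (Δ4-3-ketone, 8-OTBS, 15-OTIPS)
Product: 23 ketol with 3-oxo group and C4 bearing CH2OH (anti to C20) and CH3 (syn) in a trans-decalin (H5 anti to C20), via lithium enolate 22 (not isolated)
Conditions: Li (4 equiv), t-BuOH (1.0 equiv), NH3 (l)/THF, −78 to −33 °C; isoprene; NH3 removed, THF; CH2O (g), −78 to −40 °C; aq. NH4Cl
Reagents that add atoms: formaldehyde, C=O
Why: Dissolving-metal reduction of the enone followed by enolate trapping (Stork reductive alkylation, here a reductive aldol with formaldehyde): protonation of C5 gives the trans-fused enolate 22 with H5 anti to C20, and formaldehyde is attacked by C4 on the face anti to the axial C20 methyl, so CH2OH ends anti and the C4 methyl syn to C20.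

Step 15
Reactants: 23 ketol
Product: 24 keto pivalate (3-oxo, 18-OPiv, 8-OTBS, 15-OTIPS)
Conditions: PivCl, pyridine, 4-(dimethylamino)pyridine (cat.), CH2Cl2, 0 °C to rt
Reagents that add atoms: pivaloyl chloride, CC(C)(C)C(=O)Cl
Why: Acylation of the neopentyl-type primary alcohol with pivaloyl chloride under nucleophilic catalysis masks the β-hydroxy ketone against retro-aldol cleavage and gives an ester that survives fluoride, ylide and peracid but is cleaved by LiAlH4 in step 23.

Step 16
Reactants: 24 keto pivalate
Product: 25 C3 tosylhydrazone of 24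
Conditions: TsNHNH2 (2 equiv), EtOH, 4 Å MS, 75 °C
Reagents that add atoms: p-toluenesulfonyl hydrazide, Cc1ccc(cc1)S(=O)(=O)NN
Why: Condensation of the ketone with tosylhydrazide (hydrazone formation) is known for ketones flanked by a quaternary carbon and touches neither the ester nor the silyl ethers.

Step 17
Reactants: 25 C3 tosylhydrazone
Product: 27 3-deoxy compound (C3 methylene, 18-OPiv, 8-OTBS, 15-OTIPS), via tosylhydrazine 26 (not isolated)
Conditions: catecholborane (3 equiv), CHCl3, 0 °C to rt; then NaOAc·3H2O, 60 °C
Reagents that add atoms: none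
Why: Kabalka-type reduction of a tosylhydrazone, in which catecholborane adds hydride to C=N to give 26 and acetate triggers loss of sulfinate and N2 from the resulting diazene, turns C3 into CH2 under conditions mild enough for the pivalate and both silyl ethers.

Step 18
Reactants: 27 3-deoxy compound
Product: 28 8,15-diol 18-pivalate
Conditions: Bu4NF (5 equiv), THF, 50 °C
Reagents that add atoms: none
Why: Fluoride-induced cleavage of both silyl ethers (desilylation driven by Si–F bond formation) frees the C8 and C15 hydroxyls together while the hindered pivalate is inert.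

Step 19
Reactants: 28 8,15-diol 18-pivalate
Product: 29 15-O-TBS ether with free secondary 8-OH (18-OPiv)
Conditions: TBSCl (1.05 equiv), imidazole, CH2Cl2, −20 °C
Reagents that add atoms: tert-butyldimethylsilyl chloride, CC(C)(C)[Si](C)(C)Cl
Why: Selective silylation by steric differentiation, since the unhindered primary C15 hydroxyl should react with one equivalent of TBSCl far faster than the secondary C8 hydroxyl flanked by the C9 substituent.

Step 20
Reactants: 29 15-O-TBS 8-alcohol
Product: 30 8-ketone (18-OPiv, 15-OTBS)
Conditions: Dess–Martin periodinane, NaHCO3, CH2Cl2, rt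
Reagents that add atoms: none
Why: Dess–Martin oxidation of the secondary alcohol gives the C8 ketone under buffered conditions, and C9 should keep its configuration because the equatorial chain is the more stable arrangement.

Step 21
Reactants: 30 8-ketone
Product: 31 8(17)-alkene (exocyclic methylene on C8)
Conditions: Ph3PCH3Br, KOtBu, THF/toluene, rt to 60 °C
Reagents that add atoms: methyltriphenylphosphonium bromide, C[P+](c1ccccc1)(c1ccccc1)c1ccccc1.[Br-]
Why: Wittig methylenation with the unstabilised ylide converts the hindered C8 ketone into the exocyclic C8=C17 alkene, the pivalate being too hindered to react.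

Step 22
Reactants: 31 8(17)-alkene
Product: 32 8,17-epoxide (epoxide oxygen anti to C20, C17 syn)
Conditions: mCPBA, NaHCO3, CH2Cl2, 0 °C
Reagents that add atoms: 3-chloroperbenzoic acid, OOC(=O)c1cccc(Cl)c1
Why: Prilezhaev epoxidation of the exocyclic alkene should occur on the face anti to the axial C20 methyl, which places the epoxide oxygen anti and C17 syn to C20.

Step 23
Reactants: 32 8,17-epoxide
Product: 33 8,18-diol (tertiary 8-OH anti to C20, C17 methyl syn, primary 18-OH, 15-OTBS)
Conditions: LiAlH4, THF, 0 °C to rt
Reagents that add atoms: none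
Why: Hydride opens the epoxide by SN2 attack at the primary C17, so C8 keeps its oxygen anti to C20 and gains the C17 methyl syn to it, while the same reagent reduces the pivalate and frees the C18 alcohol.

Step 24
Reactants: 33 8,18-diol
Product: 34 18-angelate (8-OH free, 15-OTBS)
Conditions: angelic acid, 2,4,6-trichlorobenzoyl chloride, Et3N, toluene, rt; then 33, 75 °C
Reagents that add atoms: angelic acid, C/C=C(/C)C(=O)O
Why: Esterification through the mixed anhydride with 2,4,6-trichlorobenzoic acid (Yamaguchi-type) without a nucleophilic catalyst is the established way to introduce an angelate without Z to E isomerisation, and only the primary C18 hydroxyl reacts while the tertiary C8 hydroxyl does not.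

Step 25
Reactants: 34 18-angelate 15-O-TBS ether
Product: 35 18-angelate 8,15-diol
Conditions: HF·pyridine, pyridine, THF, 0 °C to rt
Reagents that add atoms: none
Why: Buffered HF·pyridine removes the primary TBS ether (desilylation) without touching the angelate or dehydrating the tertiary alcohol.

Step 26
Reactants: 35 18-angelate 8,15-diol
Product: 36 target acid, (3S)-5-[(1S,2S,4aS,5S,8aR)-2-hydroxy-2,5,8a-trimethyl-5-{[(Z)-2-methylbut-2-enoyl]oxymethyl}decahydronaphthalen-1-yl]-3-methylpentanoic acid
Conditions: 2,2,6,6-tetramethylpiperidin-1-oxyl (TEMPO, 0.2 equiv), PhI(OAc)2 (2.2 equiv), MeCN/H2O, rt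
Reagents that add atoms: water, O
Why: Nitroxyl-catalysed oxidation with PhI(OAc)2 in aqueous acetonitrile takes the primary alcohol through the aldehyde hydrate to the carboxylic acid, and neither the tertiary alcohol nor the electron-poor angelate alkene is oxidised.

**Compound list**

1 | 4-methoxy-3-methylphenol | COc1ccc(O)cc1C | starting material
2 | 4,4-dimethoxy-3-methylcyclohexa-2,5-dien-1-one | COC1(OC)C=CC(=O)C=C1C | intermediate
3 | 4,4-dimethoxy-3-methylcyclohex-2-en-1-one | COC1(OC)CCC(=O)C=C1C | intermediate
4 | (S)-4,4-dimethoxy-3-methylcyclohex-2-en-1-ol | CC1=C[C@@H](O)CCC1(OC)OC | intermediate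
5 | (S)-tert-butyl[(4,4-dimethoxy-3-methylcyclohex-2-en-1-yl)oxy]dimethylsilane | CC1=C[C@@H](O[Si](C)(C)C(C)(C)C)CCC1(OC)OC | intermediate
6 | (S)-4-(tert-butyldimethylsilyloxy)-2-methylcyclohex-2-en-1-one | CC1=C[C@@H](O[Si](C)(C)C(C)(C)C)CCC1=O | intermediate
7 | methyl hydrogen (R)-3-methylglutarate | COC(=O)C[C@H](C)CC(=O)O | starting material
8 | methyl (R)-5-hydroxy-3-methylpentanoate | COC(=O)C[C@H](C)CCO | intermediate
9 | methyl (R)-3-methyl-5-(triisopropylsilyloxy)pentanoate | COC(=O)C[C@H](C)CCO[Si](C(C)C)(C(C)C)C(C)C | intermediate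
10 | (S)-3-methyl-5-(triisopropylsilyloxy)pentan-1-ol | OCC[C@H](C)CCO[Si](C(C)C)(C(C)C)C(C)C | intermediate
11 | (R)-(5-bromo-3-methylpentyloxy)triisopropylsilane | BrCC[C@H](C)CCO[Si](C(C)C)(C(C)C)C(C)C | intermediate
12 | (R)-[3-methyl-5-(triisopropylsilyloxy)pentyl]magnesium bromide | Br[Mg]CC[C@H](C)CCO[Si](C(C)C)(C(C)C)C(C)C | intermediate
13 | (1-bromovinyl)trimethylsilane | C=C(Br)[Si](C)(C)C | starting material
14 | propanal | CCC=O | starting material
15 | [1-(trimethylsilyl)vinyl]magnesium bromide (formed in the flask) | C=C([Mg]Br)[Si](C)(C)C | intermediate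
16 | 2-(trimethylsilyl)pent-1-en-3-ol (racemic) | C=C([Si](C)(C)C)C(O)CC | intermediate
17 | 2-(trimethylsilyl)pent-1-en-3-one | C=C([Si](C)(C)C)C(=O)CC | intermediate
18 | bromomagnesium enolate of the conjugate adduct, chain on C9 anti to 8-OTBS (formed in the flask) | Br[Mg]OC1=C(C)[C@H](CC[C@H](C)CCO[Si](C(C)C)(C(C)C)C(C)C)[C@@H](O[Si](C)(C)C(C)(C)C)CC1 | intermediate
19 | α-silyl 1,5-diketone, Michael adduct with quaternary C10, mixture at the silyl-bearing carbon (formed in the flask) | CCC(=O)C(C[C@]1(C)C(=O)CC[C@H](O[Si](C)(C)C(C)(C)C)[C@H]1CC[C@H](C)CCO[Si](C(C)C)(C(C)C)C(C)C)[Si](C)(C)C | intermediate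
20 | desilylated 1,5-diketone (formed in the flask) | CCC(=O)CC[C@]1(C)C(=O)CC[C@H](O[Si](C)(C)C(C)(C)C)[C@H]1CC[C@H](C)CCO[Si](C(C)C)(C(C)C)C(C)C | intermediate
21 | (4aS,5S,6S)-6-(tert-butyldimethylsilyloxy)-1,4a-dimethyl-5-[(3S)-3-methyl-5-(triisopropylsilyloxy)pentyl]-4,4a,5,6,7,8-hexahydronaphthalen-2(3H)-one (Δ4-3-ketone; C9 chain syn, 8-OTBS anti to C20) | O=C1CC[C@]2(C)C(=C1C)CC[C@H](O[Si](C)(C)C(C)(C)C)[C@H]2CC[C@H](C)CCO[Si](C(C)C)(C(C)C)C(C)C | intermediate
22 | lithium C3–C4 enolate of the trans-fused ketone, H5 anti to C20 (formed in the flask) | CC1=C(O[Li])CC[C@]2(C)[C@@H]1CC[C@H](O[Si](C)(C)C(C)(C)C)[C@H]2CC[C@H](C)CCO[Si](C(C)C)(C(C)C)C(C)C | intermediate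
23 | ketol: 3-oxo, C4 with CH2OH anti and CH3 syn to C20, trans-decalin, 8-OTBS, 15-OTIPS | OC[C@@]1(C)C(=O)CC[C@]2(C)[C@@H]1CC[C@H](O[Si](C)(C)C(C)(C)C)[C@H]2CC[C@H](C)CCO[Si](C(C)C)(C(C)C)C(C)C | intermediate
24 | keto pivalate (18-OPiv of 23) | CC(C)(C)C(=O)OC[C@@]1(C)C(=O)CC[C@]2(C)[C@@H]1CC[C@H](O[Si](C)(C)C(C)(C)C)[C@H]2CC[C@H](C)CCO[Si](C(C)C)(C(C)C)C(C)C | intermediate
25 | C3 tosylhydrazone of 24 | CC(C)(C)C(=O)OC[C@@]1(C)C(=NNS(=O)(=O)c3ccc(C)cc3)CC[C@]2(C)[C@@H]1CC[C@H](O[Si](C)(C)C(C)(C)C)[C@H]2CC[C@H](C)CCO[Si](C(C)C)(C(C)C)C(C)C | intermediate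
26 | C3 tosylhydrazine, shown in its protonated form (formed in the flask) | CC(C)(C)C(=O)OC[C@@]1(C)C(NNS(=O)(=O)c3ccc(C)cc3)CC[C@]2(C)[C@@H]1CC[C@H](O[Si](C)(C)C(C)(C)C)[C@H]2CC[C@H](C)CCO[Si](C(C)C)(C(C)C)C(C)C | intermediate
27 | 3-deoxy compound: 18-OPiv, 8-OTBS, 15-OTIPS | CC(C)(C)C(=O)OC[C@@]1(C)CCC[C@]2(C)[C@@H]1CC[C@H](O[Si](C)(C)C(C)(C)C)[C@H]2CC[C@H](C)CCO[Si](C(C)C)(C(C)C)C(C)C | intermediate
28 | 8,15-diol 18-pivalate | CC(C)(C)C(=O)OC[C@@]1(C)CCC[C@]2(C)[C@@H]1CC[C@H](O)[C@H]2CC[C@H](C)CCO | intermediate
29 | 15-O-TBS 8-alcohol 18-pivalate | CC(C)(C)C(=O)OC[C@@]1(C)CCC[C@]2(C)[C@@H]1CC[C@H](O)[C@H]2CC[C@H](C)CCO[Si](C)(C)C(C)(C)C | intermediate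
30 | 8-ketone: 18-OPiv, 15-OTBS | CC(C)(C)C(=O)OC[C@@]1(C)CCC[C@]2(C)[C@@H]1CCC(=O)[C@H]2CC[C@H](C)CCO[Si](C)(C)C(C)(C)C | intermediate
31 | 8(17)-alkene: 18-OPiv, 15-OTBS | CC(C)(C)C(=O)OC[C@@]1(C)CCC[C@]2(C)[C@@H]1CCC(=C)[C@H]2CC[C@H](C)CCO[Si](C)(C)C(C)(C)C | intermediate
32 | 8,17-epoxide, oxygen anti to C20: 18-OPiv, 15-OTBS | CC(C)(C)C(=O)OC[C@@]1(C)CCC[C@]2(C)[C@@H]1CC[C@@]3(CO3)[C@H]2CC[C@H](C)CCO[Si](C)(C)C(C)(C)C | intermediate
33 | 8,18-diol (tertiary 8-OH anti to C20, C17 methyl syn), 15-OTBS | OC[C@@]1(C)CCC[C@]2(C)[C@@H]1CC[C@](C)(O)[C@H]2CC[C@H](C)CCO[Si](C)(C)C(C)(C)C | intermediate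
34 | 18-angelate, 8-OH, 15-OTBS | C/C=C(/C)C(=O)OC[C@@]1(C)CCC[C@]2(C)[C@@H]1CC[C@](C)(O)[C@H]2CC[C@H](C)CCO[Si](C)(C)C(C)(C)C | intermediate
35 | 18-angelate 8,15-diol | C/C=C(/C)C(=O)OC[C@@]1(C)CCC[C@]2(C)[C@@H]1CC[C@](C)(O)[C@H]2CC[C@H](C)CCO | intermediate
36 | (3S)-5-[(1S,2S,4aS,5S,8aR)-2-hydroxy-2,5,8a-trimethyl-5-{[(Z)-2-methylbut-2-enoyl]oxymethyl}decahydronaphthalen-1-yl]-3-methylpentanoic acid (labdane numbering: 4S,5S,8S,9S,10R,13S) | C/C=C(/C)C(=O)OC[C@@]1(C)CCC[C@]2(C)[C@@H]1CC[C@](C)(O)[C@H]2CC[C@H](C)CC(=O)O | target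

**Step count**

Total: 26 steps. Longest linear sequence: 19 steps (steps 1–5, 13, 14–26; the chain branch, steps 6–10, 13, 14–26, is equally long).

**Steps most likely to fail**

Step 13. The bromomagnesium enolate may add to 17 more slowly than 17 polymerises, or proton transfer may equilibrate the enolate before the quaternary centre forms. Facial selectivity at C10 may also be eroded by the silyloxy group on the attacked face. The fallback sets out from 6 and 12 and decouples the two carbon–carbon bond formations. Copper-catalysed conjugate addition in the presence of Me3SiCl gives the isolable trimethylsilyl enol ether F1, which can be purified. MeLi in THF then regenerates the regiodefined lithium enolate F2, which is added to 17 at −78 °C (Stork–Ganem protocol). KOH in MeOH removes silicon and closes ring A, and the route is rejoined at 21.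

Step 14. The lithium enolate may be protonated or may react incompletely with gaseous formaldehyde, which also polymerises. Multiple hydroxymethylation or retro-aldol loss of formaldehyde on work-up would lower the return further. The fallback sets out from 21. The same Li/NH3 reduction is quenched with Me3SiCl/Et3N to give the trimethylsilyl enol ether F3. A Lewis-acid-catalysed Mukaiyama-type hydroxymethylation with aqueous formaldehyde and Yb(OTf)3 in THF/H2O then forms the C4–C18 bond, with the same facial preference, and comes back at 23.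

Step 17. Hydride delivery to the C=N bond next to the quaternary C4 may be too slow, so that the tosylhydrazone is recovered or eliminates to the Δ2 alkene on heating with base. The fallback sets out from 24 and replaces the hydrazone chemistry by a radical deoxygenation. NaBH4 in MeOH gives the equatorial secondary alcohol F4. 1,1'-Thiocarbonyldiimidazole in hot 1,2-dichloroethane gives the thiocarbonylimidazolide F5. Bu3SnH with azobisisobutyronitrile in toluene at reflux (Barton–McCombie) removes the C3 oxygen and returns to the route at 27.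

**Further compounds**

F1 | step 13 | trimethylsilyl enol ether of the conjugate adduct of 6 and 12 | C[Si](C)(C)OC1=C(C)[C@H](CC[C@H](C)CCO[Si](C(C)C)(C(C)C)C(C)C)[C@@H](O[Si](C)(C)C(C)(C)C)CC1
F2 | step 13 | lithium enolate regenerated from F1 | [Li]OC1=C(C)[C@H](CC[C@H](C)CCO[Si](C(C)C)(C(C)C)C(C)C)[C@@H](O[Si](C)(C)C(C)(C)C)CC1
F3 | step 14 | trimethylsilyl C3–C4 enol ether of the trans-fused ketone | CC1=C(O[Si](C)(C)C)CC[C@]2(C)[C@@H]1CC[C@H](O[Si](C)(C)C(C)(C)C)[C@H]2CC[C@H](C)CCO[Si](C(C)C)(C(C)C)C(C)C
F4 | step 17 | equatorial C3 alcohol of the 18-pivalate | CC(C)(C)C(=O)OC[C@@]1(C)[C@H](O)CC[C@]2(C)[C@@H]1CC[C@H](O[Si](C)(C)C(C)(C)C)[C@H]2CC[C@H](C)CCO[Si](C(C)C)(C(C)C)C(C)C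
F5 | step 17 | C3 O-(imidazol-1-ylthiocarbonyl) derivative of F4 | CC(C)(C)C(=O)OC[C@@]1(C)[C@H](OC(=S)n3ccnc3)CC[C@]2(C)[C@@H]1CC[C@H](O[Si](C)(C)C(C)(C)C)[C@H]2CC[C@H](C)CCO[Si](C(C)C)(C(C)C)C(C)C
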